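**The question.** Ligand goes two ways. A starting complex exchanges with incoming ligand, while a protic impurity quenches that ligand.

common to all: starting complex 0.062 M; incoming ligand 0.0434 M
- beta: protic impurity 0.031 M; temperature 35 °C; run made earlier
- zeta: protic impurity 0.12 M; temperature 54 °C; run made earlier
- green: protic impurity 0.0620 M; temperature 50 °C; time 20 d
- ochre: protic impurity 0.0620 M; temperature 58 °C; time 20 d

| run | time / d | complex with one exchanged / % | starting complex / % | complex with two exchanged / % | complex with three exchanged / % |
|---|---|---|---|---|---|
| beta | 4.00 | 23.4 | 75.6 | 0 | 0 |
| beta | 8.00 | 32.0 | 66.4 | 0 | 1.0 |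
| beta | 15.0 | 33.1 | 65.7 | 0.1 | 0 |
| beta | 40.0 | 27.1 | 66.7 | 3.3 | 2.6 |
| zeta | 5.00 | 17.4 | 82.3 | 0 | 0 |
| zeta | 10.0 | 9.6 | 88.0 | 0 | 0 |
| zeta | 15.0 | 10.7 | 91.5 | 0.8 | 0.7 |
| zeta | 20.0 | 7.8 | 93.3 | 1.9 | 0 |

(readings scatter by 1 percentage point)



* which of these there is most of at the end, counted by the starting complex in it, green (complex with three exchanged / starting complex / complex with two exchanged / complex with one exchanged)
* which of these there is most of at the end, counted by the starting complex in it, ochre (complex with three exchanged / starting complex / complex with two exchanged / complex with one exchanged)
* final amount of the leader among these, as a percentage of the starting complex charged, in green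
* final amount of the leader among these, as a percentage of the starting complex charged, in ochre

**Bench rule.** With impurity in excess, I would treat quenching as pseudo-first-order: the impurity stays at its charge, and the ligand decays with one rate constant. In the zeta run, hotter and richer in impurity than beta, complex with one exchanged reads 17.4% and then 7.8%, while starting complex climbs to 93.3%. The beta run still reads 66.7% of starting complex at 40.0 d.

**Its border.** The rule wants about a 10-fold excess, but green and ochre carry impurity at 1.43 times the ligand charge, far less. So the impurity cannot be held constant, and the rate stays second order. Taking quenching as one for one, I reckon 30.0% for green and ochre. This is the impurity floor, the share of its own charge that the impurity keeps once the whole ligand charge is quenched: one minus ligand charge over impurity charge. I expect starting complex to lead in both flasks, with quenching slowing as the impurity falls.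

**The forecast.** It names starting complex for green at 77% and starting complex for ochre at 83%. Its ground: “the ligand is eventually lost”.

**The result.** Starting complex leads, at 83.6% in green and 90.0% in ochre, which is 6.6 percentage points and 7 points above the forecast.

    complex with two exchanged + incoming ligand ⇌ leaving ligand + complex with three exchanged (K = 3.60, k = 7.30 × 10⁻⁵ /M/s, Ea = 93.0 kJ/mol, ΔH = −37.0 kJ/mol)
    protic impurity + incoming ligand → quenched reagent (k = 7.00 × 10⁻⁵ /M/s, Ea = 93.0 kJ/mol)
    complex with one exchanged + incoming ligand ⇌ leaving ligand + complex with two exchanged (K = 1.60, k = 1.20 × 10⁻⁵ /M/s, Ea = 69.0 kJ/mol, ΔH = −23.0 kJ/mol)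
    complex with three exchanged + incoming ligand ⇌ leaving ligand + complex with four exchanged (K = 23.0, k = 1.60 × 10⁻⁴ /M/s, Ea = 69.0 kJ/mol, ΔH = 7.00 kJ/mol)
    starting complex + incoming ligand ⇌ leaving ligand + complex with one exchanged (K = 0.930, k = 1.20 × 10⁻⁴ /M/s, Ea = 85.0 kJ/mol, ΔH = −7.00 kJ/mol)
    (constants at 50 °C)

In green, the first exchange relaxes with a half-life of 0.881 d at 20.0 d, shorter than the 35.9 d of the second exchange and short against the run's 20 d. At that time green has 3.9% of its ligand charge still unbound, and its impurity stands at 52% of its charge, above the floor of 30.0% but down by 48.0%, which is no constant concentration.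

**A neighbour.** A further flask, like green but with 0.15 M of impurity, has a floor of 71.1%. At 20.0 d this flask keeps 75% of its impurity charge, above that floor, with 0.72% of its ligand charge still unbound and 90.7% of starting complex.

The data stem from a simulated flask from invented constants; scatter was added.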